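## The problem

2-(4-Hydroxyphenyl)ethyl pentacosanoate (7) is the ester of an unbranched, saturated C25 acid with the primary alcohol of a 4-hydroxyphenethyl unit. It has one benzene ring, no ring to be built and no stereocentre, so no question of stereocontrol arises. The task is to join three pieces, the phenol ring, the O–CH2–CH2 linker and the acyl chain, in few steps and without a statistical mixture. Two groups set the limits. The free phenol is acidic, easily oxidised and competes with an aliphatic alcohol for any acylating agent. The ester will not tolerate hydroxide, alkoxide, hydride or hard organometallics. The chain adds a practical limit: homologues differing by one CH2 cannot be separated from a waxy ester, so the C25 unit is best bought at full length and never cut or extended. The feature that opens a convergent route is the sp2–sp3 bond between the ring carbon para to the hydroxyl and the benzylic CH2 of the linker. Both of its carbons can be written as bromides: the aryl one in a protected 4-bromophenol, the alkyl one in a 2-bromoethyl ester that already carries the whole chain.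

## Retrosynthesis

**Target 7 to silyl ether 6.** The bond cut is the O–Si bond of a phenol protecting group. The phenol must be masked during the carbon–carbon bond formation. A tert-butyldimethylsilyl ether is preferred to a benzyl ether or an acyl group because it has no weak C–H bond for a bromine atom or silyl radical to attack, and it does not turn the ring into an acyl donor. It comes off with buffered fluoride, which leaves an alkyl ester alone. Precursor 6 differs from 7 only by this group. The forward step must cleave Si–O without a base strong enough to move or hydrolyse the acyl group.

**Silyl ether 6 to aryl bromide 2 and bromo ester 5.** The bond cut joins the ring carbon para to oxygen and the benzylic CH2. Its neighbours are the ester C–O bond, the CH2–CH2 bond of the linker and the C–C bonds of the chain.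
- The ester cut is the textbook one, but it places the acylation late, on a phenol-bearing alcohol that must itself be assembled and differentiated.
- The linker CH2–CH2 cut needs a benzylic organometallic.
- Cuts within the chain give up the purchased C25 unit.

The aryl–CH2 cut gives two bench-stable bromides, each one step from commerce, and puts the ester in place before the halves meet. It is served by a reductive cross-electrophile coupling in which nickel activates the aryl bromide and a silyl radical activates the alkyl bromide. The simplification is large: 6 has 39 carbons, while 2 and 5 carry 12 and 27, and neither needs a carbon–metal bond. The forward reaction must give cross- over homo-coupling, achieve oxidative addition on an electron-rich ring, and keep the acyloxy group β to the reacting carbon.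

**Bromo ester 5 to acid 3 and alcohol 4.** The acyl C–O bond is cut. Pentacosanoic acid (3) and 2-bromoethanol (4) are both commercial, and the acid-catalysed esterification with removal of water needs no activating reagent. The forward step only has to leave the primary C–Br bond alone.

**Aryl bromide 2 to phenol 1.** The O–Si bond is cut. 4-Bromophenol (1) is silylated under standard conditions.

## Roads not taken

**Alternative 1:** The cut is the C10–C11 bond of the acyl chain, drawn as an alkene.
- Forward step: 2-[4-(benzyloxy)phenyl]ethyl undec-10-enoate (A2) and an excess of 1-hexadecene (A3) undergo cross-metathesis with second-generation Grubbs catalyst, RuCl2(=CHPh)(PCy3)(H2IMes). The product is 2-[4-(benzyloxy)phenyl]ethyl (E)-pentacos-10-enoate (A1). Hydrogenation over Pd/C would then saturate the alkene and remove the benzyl ether in one operation to give 7.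
- Merits: both chain pieces are commodity chemicals, no C25 acid has to be bought, the alkene geometry is irrelevant, and the end game is a single step. In cost of materials and ease of scale-up this road is better than the chosen one.
- Weak points: A2 and A3 are unhindered terminal alkenes of equal reactivity, so the outcome is statistical. The self-metathesis products of A3 and A2 are waxes that must be separated from the waxy A1. More seriously, ruthenium hydrides formed from the catalyst shift terminal double bonds before metathesis. This gives acyl chains one carbon shorter or longer, which after hydrogenation cannot be separated from 7.
- Comparison: the step count is about the same. Against the cheaper feedstocks, the chosen plan sets a chain bought as a single homologue and never touched, and a coupling whose selectivity is mechanistic and not statistical.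

**Alternative 2:** The cut is the C8–C9 bond of the acyl chain.
- Forward step: mixed Kolbe electrolysis of 9-[2-(4-acetoxyphenyl)ethoxy]-9-oxononanoic acid (A5) with an excess of stearic acid (A6) at a Pt anode couples two primary alkyl radicals. The product is 2-(4-acetoxyphenyl)ethyl pentacosanoate (A4). Selective removal of the aryl acetate then gives 7.
- Merits: the odd chain is made from two cheap acids, and the carbon–carbon bond forms without a transition-metal catalyst or organometallic reagent. On materials cost and metal content it is better than the chosen plan.
- Weak points: radical–radical coupling is statistical, so the symmetrical dimers from A5 and from A6 form beside A4. Disproportionation and over-oxidation add alkenes, alcohols and ethers of similar polarity. The partly neutralised methanolic medium threatens the aryl acetate by methanolysis. The acetoxyphenyl ring may itself be oxidised at the high anode potential. Long-chain carboxylate salts dissolve poorly. The final step must discriminate an aryl acetate from an alkyl ester, which is possible but needs care.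
- Comparison: the chosen plan pays for iridium, nickel and a purchased C25 acid. In return it gives a two-component coupling of defined stoichiometry, and neither the ring nor the ester meets an anode or an alkoxide.

**Alternative 3:** The cut is the CH2–CH2 bond of the linker.
- Forward step: 4-(benzyloxy)benzylzinc chloride (A8) and chloromethyl pentacosanoate (A9) couple under NiCl2(dme) and a 2,6-bis(oxazolinyl)pyridine ligand. The product is 2-[4-(benzyloxy)phenyl]ethyl pentacosanoate (A7). Hydrogenolysis over Pd/C gives 7.
- Merits: the electrophilic carbon of A9 carries its oxygen in the α position, so the derived radical is stabilised and the nickel alkyl has neither a β-hydrogen nor a β-leaving group. The β-elimination concern of the chosen plan does not exist here. No light source is needed, and the benzyl ether leaves under neutral conditions. In these respects it is as good or better.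
- Weak points: A8 must be made from an electron-rich benzylic halide that tends to Wurtz-couple on zinc insertion, and it homocouples readily under nickel. A9 is a hard alkylating and acylating agent that can react with the organozinc without the catalyst. The established couplings of α-haloalkyl esters join secondary electrophiles to alkylzinc reagents, so a primary chloromethyl ester with a benzylzinc lies a step outside them. The route is also longer, since the zinc reagent takes two to three steps.
- Comparison: the chosen plan sets against this two air-stable partners, each one step from commerce, no carbon–metal reagent, and a reaction class already established for aryl bromides with primary alkyl bromides.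

Key step: step 3

Remark: the target and all route compounds are achiral, so no stereodescriptors appear; 1, 3 and 4 are taken as commercial.

Step 1
Reactants: 1 4-bromophenol
Product: 2 (4-bromophenoxy)(tert-butyl)dimethylsilane
Conditions: TBSCl (1.1 equiv), imidazole (2.2 equiv), DMF, 0 °C to rt
Reagents that add atoms: tert-butyldimethylsilyl chloride (TBSCl), CC(C)(C)[Si](C)(C)Cl
Why: Imidazole-promoted O-silylation of a phenol (Corey silylation); imidazole activates the silyl chloride and takes up HCl, and the aryl C–Br bond is untouched.

Step 2
Reactants: 3 pentacosanoic acid; 4 2-bromoethanol
Product: 5 2-bromoethyl pentacosanoate
Conditions: 4 (3 equiv), p-TsOH·H2O (5 mol%), toluene, reflux, Dean–Stark trap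
Reagents that add atoms: none
Why: Fischer esterification driven to completion by azeotropic removal of water and an excess of the cheap alcohol 4; hot toluene dissolves the waxy acid, and the primary C–Br bond is not displaced in an acidic, non-nucleophilic medium.

Step 3
Reactants: 2 (4-bromophenoxy)(tert-butyl)dimethylsilane; 5 2-bromoethyl pentacosanoate
Product: 6 2-[4-(tert-butyldimethylsilyloxy)phenyl]ethyl pentacosanoate
Conditions: 2 (1.5 equiv), 5 (1.0 equiv), NiCl2(dme) (5 mol%), 4,4'-di-tert-butyl-2,2'-bipyridine (5 mol%), Ir[dF(CF3)ppy]2(dtbbpy)PF6 (1 mol%), (Me3Si)3SiH (1.3 equiv), Na2CO3 (2 equiv), degassed DME, 450 nm LEDs, 30 °C
Reagents that add atoms: none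
Why: This is the nickel and photoredox cross-electrophile coupling of an aryl bromide with a primary alkyl bromide driven by silyl-radical halogen abstraction, a known reaction type applied here to a β-acyloxy alkyl bromide. The excited trivalent iridium photocatalyst oxidises bromide to a bromine atom, which takes hydrogen from (Me3Si)3SiH, and the resulting silyl radical abstracts bromine from 5 to give the primary 2-(acyloxy)ethyl radical. In parallel, zerovalent nickel bound to the bipyridine inserts into the C–Br bond of 2 to give a divalent arylnickel bromide, which captures the alkyl radical; the trivalent aryl(alkyl)nickel then reductively eliminates the aryl–CH2 bond of 6, and the monovalent nickel bromide left behind is reduced back to zerovalent nickel by the reduced iridium complex. No ring closes and no stereocentre is formed. The selectivity needed is cross- over homo-coupling, and it rests on the two bromides being activated by different agents: the sp2 C–Br bond by oxidative addition at nickel, the weaker sp3 C–Br bond by the nucleophilic silyl radical. Reductive elimination from trivalent nickel is fast, so β-acyloxy elimination should not compete, a 1,2-acyloxy shift in the radical would be degenerate on this symmetrical two-carbon unit, and with a silane as terminal reductant no β-acyloxy organozinc or organomanganese species can form and collapse to ethene and carboxylate. The silyl ether, the ester and the C25 chain are inert to silane, carbonate and visible light; 2 is used in excess because 5 carries the costly acid.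

Step 4
Reactants: 6 2-[4-(tert-butyldimethylsilyloxy)phenyl]ethyl pentacosanoate
Product: 7 2-(4-hydroxyphenyl)ethyl pentacosanoate
Conditions: Bu4NF (1.2 equiv), AcOH (1.5 equiv), THF, 0 °C to rt
Reagents that add atoms: none
Why: Fluoride-mediated desilylation of an aryl silyl ether, fast because of the strong Si–F bond and the good phenoxide leaving group; acetic acid protonates the phenoxide at once, so neither saponification nor acyl transfer of the alkyl ester should set in.

## Compound list

1 | 4-bromophenol | Oc1ccc(Br)cc1 | starting material
2 | (4-bromophenoxy)(tert-butyl)dimethylsilane | CC(C)(C)[Si](C)(C)Oc1ccc(Br)cc1 | intermediate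
3 | pentacosanoic acid | CCCCCCCCCCCCCCCCCCCCCCCCC(=O)O | starting material
4 | 2-bromoethanol | OCCBr | starting material
5 | 2-bromoethyl pentacosanoate | CCCCCCCCCCCCCCCCCCCCCCCCC(=O)OCCBr | intermediate
6 | 2-[4-(tert-butyldimethylsilyloxy)phenyl]ethyl pentacosanoate | CCCCCCCCCCCCCCCCCCCCCCCCC(=O)OCCc1ccc(O[Si](C)(C)C(C)(C)C)cc1 | intermediate
7 | 2-(4-hydroxyphenyl)ethyl pentacosanoate | CCCCCCCCCCCCCCCCCCCCCCCCC(=O)OCCc1ccc(O)cc1 | target

## Step count and risks

Total steps: 4. Longest linear sequence: 3 steps (steps 2, 3 and 4 from acid 3; equally steps 1, 3 and 4 from phenol 1).

**Step 3 (key step).**
- What may go wrong: oxidative addition of zerovalent nickel to the electron-rich silyloxy-substituted ring may be slow. The alkyl radical would then be quenched by hydrogen-atom transfer from the silane (hydrodebromination of 5) before an arylnickel can capture it. Halogen abstraction from the excess aryl bromide would waste silane in the same way. β-Acyloxy elimination could intrude if low-valent nickel engages the alkyl bromide directly. Poor solubility of the waxy ester in DME near room temperature could also limit light penetration and mixing.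
- Fallback, setting out from 2 and 3 and returning at 6: the same aryl–CH2 bond is made by polar chemistry. Bromide 2 is converted with Mg in THF into [4-(tert-butyldimethylsilyloxy)phenyl]magnesium bromide F1. F1 opens ethylene oxide under CuI catalysis and gives, after NH4Cl quench, 2-[4-(tert-butyldimethylsilyloxy)phenyl]ethanol F2. F2 is then acylated with acid 3 (EDC·HCl, DMAP, CH2Cl2) to give 6, and step 4 follows unchanged.

**Step 2.**
- What may go wrong: incomplete esterification of the sparingly soluble acid. On prolonged heating with acid the C–Br bond may also erode, through displacement of bromide by the carboxylic acid or by a second molecule of the alcohol.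
- Fallback, setting out from 3 and returning at 5: the O–CH2 bond is formed in place of the acyl C–O bond. Acid 3 is converted with K2CO3 in DMF into potassium pentacosanoate F3, which is alkylated in the same flask by a large excess of 1,2-dibromoethane at 60 °C to give 5. The excess suppresses double displacement.

**Step 4.**
- What may go wrong: loss or migration of the acyl group. Basic fluoride, or phenoxide formed faster than it is protonated, could bring about hydrolysis by adventitious water or transesterification onto the phenol oxygen. Silyl cleavage may also be incomplete if the medium is over-buffered.
- Fallback, setting out from 1 and returning at 7: the protecting group is changed to one removed under neutral reductive conditions. Phenol 1 is benzylated (benzyl bromide, K2CO3, acetone, reflux) to 1-(benzyloxy)-4-bromobenzene F4. F4 is coupled with 5 under the conditions of step 3 to give 2-[4-(benzyloxy)phenyl]ethyl pentacosanoate F5, the structure also met as A7. F5 is hydrogenolysed (H2, Pd/C, EtOAc/THF, rt) to 7. The ester oxygen sits on a homobenzylic carbon and is not cleaved.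

## Further compounds

F1 | step 3 | [4-(tert-butyldimethylsilyloxy)phenyl]magnesium bromide | CC(C)(C)[Si](C)(C)Oc1ccc([Mg]Br)cc1
F2 | step 3 | 2-[4-(tert-butyldimethylsilyloxy)phenyl]ethanol | CC(C)(C)[Si](C)(C)Oc1ccc(CCO)cc1
F3 | step 2 | potassium pentacosanoate | CCCCCCCCCCCCCCCCCCCCCCCCC(=O)[O-].[K+]
F4 | step 4 | 1-(benzyloxy)-4-bromobenzene | Brc1ccc(OCc2ccccc2)cc1
F5 | step 4 | 2-[4-(benzyloxy)phenyl]ethyl pentacosanoate | CCCCCCCCCCCCCCCCCCCCCCCCC(=O)OCCc1ccc(OCc2ccccc2)cc1
A1 | alternative 1 | 2-[4-(benzyloxy)phenyl]ethyl (E)-pentacos-10-enoate | CCCCCCCCCCCCCC/C=C/CCCCCCCCC(=O)OCCc1ccc(OCc2ccccc2)cc1
A2 | alternative 1 | 2-[4-(benzyloxy)phenyl]ethyl undec-10-enoate | C=CCCCCCCCCC(=O)OCCc1ccc(OCc2ccccc2)cc1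
A3 | alternative 1 | 1-hexadecene | C=CCCCCCCCCCCCCCC
A4 | alternative 2 | 2-(4-acetoxyphenyl)ethyl pentacosanoate | CCCCCCCCCCCCCCCCCCCCCCCCC(=O)OCCc1ccc(OC(C)=O)cc1
A5 | alternative 2 | 9-[2-(4-acetoxyphenyl)ethoxy]-9-oxononanoic acid | OC(=O)CCCCCCCC(=O)OCCc1ccc(OC(C)=O)cc1
A6 | alternative 2 | stearic acid | CCCCCCCCCCCCCCCCCC(=O)O
A7 | alternative 3 | 2-[4-(benzyloxy)phenyl]ethyl pentacosanoate | CCCCCCCCCCCCCCCCCCCCCCCCC(=O)OCCc1ccc(OCc2ccccc2)cc1
A8 | alternative 3 | 4-(benzyloxy)benzylzinc chloride | Cl[Zn]Cc1ccc(OCc2ccccc2)cc1
A9 | alternative 3 | chloromethyl pentacosanoate | CCCCCCCCCCCCCCCCCCCCCCCCC(=O)OCCl
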